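**Plan**

1. Numbering: each half is a coumarin (O1, C2–C4, C4a–C8a) carrying a fused pyran (O1′, C2′, C3′, C4′). The retrosynthesis cuts, in order: (a) both lactone O1–C2 bonds, giving an all-cis seco diester/diphenol that is achiral (meso), because the target's chirality lies only in which phenol is paired with which carboxyl; (b) in both pyran rings O1′–C7 and C3′=C4′; (c) the two cyclobutane C3–C4 bonds between the halves, back to a 7-fluoro-8-formylcoumarin.
2. Forward order of rings: coumarin pyranone ring, then the cyclobutane by syn head-to-tail [2+2] photodimerisation, lactones opened to a base-stable meso tert-butyl ester/SEM ether, both pyran rings in one operation, helpers (sulfonyl, SEM) removed, both lactone rings closed last.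
3. Enabling feature: on each benzo ring the future C4′ sits on C8, between fluorine-bearing C7 and oxygen-bearing C8a. As a formyl group it activates C7–F for substitution by the tertiary alkoxide oxygen (future O1′) and then accepts the sulfonyl-stabilised carbanion (future C3′).
4. Stereochemistry: the all-cis relative configuration of the four cyclobutane CH comes from the stacked, suprafacial photodimerisation (racemic material suffices). The absolute configuration comes from the final catalyst-controlled desymmetrising double lactonisation of the meso diphenol.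

Key step: step 7

Remark: 6 is made and carried as the racemate; opening both lactones gives one meso compound (7), so no resolution is needed and the absolute configuration is set only in step 10. SEM = [2-(trimethylsilyl)ethoxy]methyl; coumarin numbering is kept for the benzo carbons throughout.

**Step 1**
Reactants: 1 3-fluoro-2-methylphenol
Product: 2 4-fluoro-2-hydroxy-3-methylbenzaldehyde
Conditions: MgCl2, Et3N, (CH2O)n, MeCN, reflux
Reagents that add atoms: paraformaldehyde (as formaldehyde), C=O
Why: Magnesium-phenoxide-directed ortho-formylation (Casnati–Skattebøl reaction) should place the formyl group at C6 of 1, the only free position ortho to the hydroxyl group.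

**Step 2**
Reactants: 2 4-fluoro-2-hydroxy-3-methylbenzaldehyde
Product: 3 7-fluoro-8-methyl-2H-chromen-2-one
Conditions: Ph3P=CHCO2Et, PhNEt2, reflux
Reagents that add atoms: ethyl (triphenylphosphoranylidene)acetate, CCOC(=O)C=P(c1ccccc1)(c1ccccc1)c1ccccc1
Why: Wittig olefination of the salicylaldehyde with the stabilised ylide, followed at this temperature by E/Z equilibration of the 2-hydroxycinnamate and lactonisation, should give the coumarin in one pot.

**Step 3**
Reactants: 3 7-fluoro-8-methyl-2H-chromen-2-one
Product: 5 7-fluoro-2-oxo-2H-chromene-8-carbaldehyde, via dibromide 4 (not isolated)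
Conditions: NBS (2.2 equiv), AIBN (cat.), PhCF3, reflux; then AgNO3, H2O–EtOH, 70 °C
Reagents that add atoms: water, O
Why: Wohl–Ziegler bromination should take the only benzylic C–H bonds (8-CH3) to the gem-dibromide, and silver-assisted hydrolysis of this benzal bromide should give the aldehyde, the coumarin lactone being inert to both.

**Step 4**
Reactants: 5 7-fluoro-2-oxo-2H-chromene-8-carbaldehyde (two molecules)
Product: 6 racemic syn head-to-tail cyclobutane bis-lactone dimer of 5
Conditions: BF3·OEt2 (0.6 equiv), CH2Cl2, hν (366 nm), 0 °C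
Reagents that add atoms: none
Why: Lewis-acid-promoted [2+2] photodimerisation of a coumarin: the BF3-complexed excited molecule should add to an uncomplexed ground-state molecule through a π-stacked, dipole-opposed (head-to-tail) pair, and suprafacial bonding on both stacked C3=C4 faces puts the four cyclobutane hydrogens cis (relative configuration only; racemate).

**Step 5**
Reactants: 6 racemic syn head-to-tail cyclobutane bis-lactone dimer of 5
Product: 7 meso di-tert-butyl all-cis-2,4-bis[4-fluoro-3-formyl-2-(SEM-oxy)phenyl]cyclobutane-1,3-dicarboxylate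
Conditions: KOtBu (2.1 equiv), THF, −78 → −40 °C; then SEM-Cl, −40 → 0 °C
Reagents that add atoms: potassium tert-butoxide, CC(C)(C)[O-].[K+]; 2-(trimethylsilyl)ethoxymethyl chloride, C[Si](C)(C)CCOCCl
Why: Transesterification of the two aryl-ester lactones by tert-butoxide is far faster at −78 °C than SNAr at C7–F, the liberated phenoxides are capped by Williamson alkylation, and opening both lactones turns either enantiomer of 6 into the same meso compound without touching a stereocentre.

**Step 6**
Reactants: 8 sodium benzenesulfinate; 9 2,2-dimethyloxirane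
Product: 10 2-methyl-1-(phenylsulfonyl)propan-2-ol
Conditions: AcOH (1 equiv), H2O–EtOH, 60 °C
Reagents that add atoms: none
Why: S-Alkylation of the sulfinate by SN2 opening of the epoxide at its CH2 terminus (epoxide ring-opening) should give the β-hydroxy sulfone.

**Step 7**
Reactants: 7 meso di-tert-butyl all-cis-2,4-bis[4-fluoro-3-formyl-2-(SEM-oxy)phenyl]cyclobutane-1,3-dicarboxylate; 10 2-methyl-1-(phenylsulfonyl)propan-2-ol (two molecules react)
Product: 13 meso di-tert-butyl all-cis-2,4-bis[2,2-dimethyl-3-(phenylsulfonyl)-5-(SEM-oxy)-2H-chromen-6-yl]cyclobutane-1,3-dicarboxylate, via bis-ether dialdehyde 11 (not isolated), via bis-acetoxysulfone 12 (not isolated)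
Conditions: NaH (2.4 equiv), 10 (2.6 equiv), DMF, 0 → 40 °C; then Ac2O, 0 °C; then DBU, 25 °C
Reagents that add atoms: none
Why: Proposed new method: the sodium alkoxide of 10 should displace fluoride at C7 of each benzo ring through a Meisenheimer adduct stabilised by the ortho formyl group on C8 (oxa-SNAr, forming O1′–C7), after which the residual alkoxide equilibrates the α-sulfonyl carbanion C3′, which adds to the same formyl carbon C4′ in a 6-exo-trig aldol closure of the pyran ring; acetylation and DBU-induced E1cB loss of acetate then give C3′=C4′. The closest known reaction type is the domino SNAr/aldol condensation of 2-fluorobenzaldehydes with glycolate or thioglycolate esters to benzofurans and benzothiophenes, extended here to a β-hydroxy sulfone as the O,C-dinucleophile and to a six-membered ring. No new stereocentre survives: the transient C3′/C4′ centres of 12 are erased by the elimination, and the four cyclobutane centres are spectators. The step needs chemoselectivity for C–F substitution over attack at the carboxyl groups; this is secured by the tert-butyl esters (too hindered for acyl transfer), by the SEM ethers (no phenoxide that would switch off the formyl activation) and by the fact that only the C–F bond ortho to the formyl group is activated. Epimerisation of the all-cis cyclobutane should be avoided because the only bases present after the substitution are a sub-stoichiometric tertiary alkoxide, buffered by the more acidic sulfone C–H, and DBU, neither of which should enolise a hindered tert-butyl ester at 25–40 °C. The sulfonyl group is the temporary activating group and is removed in step 8.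

**Step 8**
Reactants: 13 meso di-tert-butyl all-cis-2,4-bis[2,2-dimethyl-3-(phenylsulfonyl)-5-(SEM-oxy)-2H-chromen-6-yl]cyclobutane-1,3-dicarboxylate
Product: 14 meso di-tert-butyl all-cis-2,4-bis[2,2-dimethyl-5-(SEM-oxy)-2H-chromen-6-yl]cyclobutane-1,3-dicarboxylate
Conditions: Na/Hg (6% Na), Na2HPO4, MeOH–THF, −20 °C
Reagents that add atoms: none
Why: Reductive desulfonylation of the vinyl sulfones by electron transfer from sodium amalgam (the reductive stage of the Julia olefination) should replace each C3′–S bond by C–H with the ring-locked double bond retained, tert-butyl esters and SEM ethers being inert.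

**Step 9**
Reactants: 14 meso di-tert-butyl all-cis-2,4-bis[2,2-dimethyl-5-(SEM-oxy)-2H-chromen-6-yl]cyclobutane-1,3-dicarboxylate
Product: 15 meso di-tert-butyl all-cis-2,4-bis(5-hydroxy-2,2-dimethyl-2H-chromen-6-yl)cyclobutane-1,3-dicarboxylate
Conditions: Bu4NF, THF–DMPU, 60 °C; NH4Cl (aq)
Reagents that add atoms: none
Why: Fluoride-induced fragmentation of the SEM ethers (attack at silicon, loss of ethene and formaldehyde) should free both phenols, and a phenoxide cannot expel tert-butoxide from the hindered esters, so no uncatalysed lactonisation erodes the later stereocontrol.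

**Step 10**
Reactants: 15 meso di-tert-butyl all-cis-2,4-bis(5-hydroxy-2,2-dimethyl-2H-chromen-6-yl)cyclobutane-1,3-dicarboxylate
Product: 17 CNP0167575.1 (syn head-to-tail seselin dimer in the configuration given), via mono-lactone 16 (not isolated)
Conditions: TRIP [3,3′-bis(2,4,6-triisopropylphenyl)-1,1′-binaphthyl-2,2′-diyl hydrogen phosphate] (10 mol%; the enantiomer of the acid that leads to 17, chosen by trial), toluene, 5 Å molecular sieves, 40 °C
Reagents that add atoms: none
Why: Proposed new method: the chiral phosphoric acid should activate a tert-butyl ester while hydrogen-bonding the attacking phenol, and because each phenol is flanked by two enantiotopic ester groups (mirror plane through cyclobutane C2 and C4) the catalyst decides which ester the first phenol takes, a single choice that fixes the absolute configuration of all four stereocentres since the second lactonisation is then constitutionally forced; the closest known reaction type is the chiral-phosphoric-acid-catalysed desymmetrising lactonisation of prochiral hydroxy di-tert-butyl malonates.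

**Compound list**

1 | 3-fluoro-2-methylphenol | Cc1c(O)cccc1F | starting material
2 | 4-fluoro-2-hydroxy-3-methylbenzaldehyde | Cc1c(F)ccc(C=O)c1O | intermediate
3 | 7-fluoro-8-methyl-2H-chromen-2-one | Cc1c(F)ccc2ccc(=O)oc12 | intermediate
4 | 8-(dibromomethyl)-7-fluoro-2H-chromen-2-one | BrC(Br)c1c(F)ccc2ccc(=O)oc12 | intermediate (not isolated)
5 | 7-fluoro-2-oxo-2H-chromene-8-carbaldehyde | O=Cc1c(F)ccc2ccc(=O)oc12 | intermediate
6 | racemic syn head-to-tail cyclobutane bis-lactone dimer of 5 (C3 of each unit bonded to C4 of the other; all four cyclobutane H cis; one enantiomer drawn) | O=Cc1c(F)ccc2c1OC(=O)[C@H]3[C@@H]2[C@H]4C(=O)Oc5c(C=O)c(F)ccc5[C@H]43 | intermediate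
7 | di-tert-butyl all-cis-2,4-bis{4-fluoro-3-formyl-2-[[2-(trimethylsilyl)ethoxy]methoxy]phenyl}cyclobutane-1,3-dicarboxylate (meso) | CC(C)(C)OC(=O)[C@H]1[C@@H](c2ccc(F)c(C=O)c2OCOCC[Si](C)(C)C)[C@@H](C(=O)OC(C)(C)C)[C@H]1c3ccc(F)c(C=O)c3OCOCC[Si](C)(C)C | intermediate
8 | sodium benzenesulfinate | [Na+].[O-]S(=O)c1ccccc1 | starting material
9 | 2,2-dimethyloxirane | CC1(C)CO1 | starting material
10 | 2-methyl-1-(phenylsulfonyl)propan-2-ol | CC(C)(O)CS(=O)(=O)c1ccccc1 | intermediate
11 | di-tert-butyl all-cis-2,4-bis{3-formyl-4-[2-methyl-1-(phenylsulfonyl)propan-2-yloxy]-2-(SEM-oxy)phenyl}cyclobutane-1,3-dicarboxylate (meso) | CC(C)(C)OC(=O)[C@H]1[C@@H](c2ccc(OC(C)(C)CS(=O)(=O)c3ccccc3)c(C=O)c2OCOCC[Si](C)(C)C)[C@@H](C(=O)OC(C)(C)C)[C@H]1c4ccc(OC(C)(C)CS(=O)(=O)c5ccccc5)c(C=O)c4OCOCC[Si](C)(C)C | intermediate (not isolated)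
12 | di-tert-butyl all-cis-2,4-bis[4-acetoxy-2,2-dimethyl-3-(phenylsulfonyl)-5-(SEM-oxy)chroman-6-yl]cyclobutane-1,3-dicarboxylate (mixture of epimers at chroman C3 and C4, left undefined) | CC(C)(C)OC(=O)[C@H]1[C@@H](c2ccc3OC(C)(C)C(S(=O)(=O)c4ccccc4)C(OC(C)=O)c3c2OCOCC[Si](C)(C)C)[C@@H](C(=O)OC(C)(C)C)[C@H]1c5ccc6OC(C)(C)C(S(=O)(=O)c7ccccc7)C(OC(C)=O)c6c5OCOCC[Si](C)(C)C | intermediate (not isolated)
13 | di-tert-butyl all-cis-2,4-bis[2,2-dimethyl-3-(phenylsulfonyl)-5-(SEM-oxy)-2H-chromen-6-yl]cyclobutane-1,3-dicarboxylate (meso) | CC(C)(C)OC(=O)[C@H]1[C@@H](c2ccc3OC(C)(C)C(S(=O)(=O)c4ccccc4)=Cc3c2OCOCC[Si](C)(C)C)[C@@H](C(=O)OC(C)(C)C)[C@H]1c5ccc6OC(C)(C)C(S(=O)(=O)c7ccccc7)=Cc6c5OCOCC[Si](C)(C)C | intermediate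
14 | di-tert-butyl all-cis-2,4-bis[2,2-dimethyl-5-(SEM-oxy)-2H-chromen-6-yl]cyclobutane-1,3-dicarboxylate (meso) | CC(C)(C)OC(=O)[C@H]1[C@@H](c2ccc3OC(C)(C)C=Cc3c2OCOCC[Si](C)(C)C)[C@@H](C(=O)OC(C)(C)C)[C@H]1c4ccc5OC(C)(C)C=Cc5c4OCOCC[Si](C)(C)C | intermediate
15 | di-tert-butyl all-cis-2,4-bis(5-hydroxy-2,2-dimethyl-2H-chromen-6-yl)cyclobutane-1,3-dicarboxylate (meso) | CC(C)(C)OC(=O)[C@H]1[C@@H](c2ccc3OC(C)(C)C=Cc3c2O)[C@@H](C(=O)OC(C)(C)C)[C@H]1c4ccc5OC(C)(C)C=Cc5c4O | intermediate
16 | mono-lactone: one pyranocoumarin lactone closed, the other half still tert-butyl ester and free phenol (all-cis cyclobutane) | CC1(C)C=Cc2c(ccc3c2OC(=O)[C@H]2[C@@H]3[C@@H](C(=O)OC(C)(C)C)[C@H]2c4ccc5OC(C)(C)C=Cc5c4O)O1 | intermediate (not isolated)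
17 | CNP0167575.1, syn head-to-tail cyclobutane dimer of seselin (enantiomer as given) | CC1(C)C=Cc2c(ccc3c2OC(=O)[C@H]2[C@@H]3[C@H]3C(=O)Oc4c5c(ccc4[C@H]32)OC(C)(C)C=C5)O1 | target

**Step count**

Total steps: 10. Longest linear sequence: 9 (steps 1–5 and 7–10, from 1); step 6 is a one-step branch.

**Three steps most likely to fail**

1. Step 7 (labelled). The α-sulfonyl carbanion of 11 may expel the aryloxide (E1cB) instead of closing the ring. The reagent alkoxide may fragment to acetone and the sulfonylmethyl anion. The second substitution at the hindered benzaldehyde may stall. Long basic contact may epimerise a cyclobutane CH next to an ester. The fallback sets out from 7 and returns at 14, using only known reactions. Compound 7 is treated with the sodium alkoxide of 2-methylbut-3-en-2-ol (NaH, DMF) in a plain twofold oxa-SNAr to give the bis(1,1-dimethylallyl aryl ether) dialdehyde F1. Wittig methylenation (Ph3P=CH2, THF, 0 °C) gives the bis-styrene F2. Twofold ring-closing metathesis with the second-generation Grubbs catalyst (CH2Cl2, 40 °C) closes both pyran rings with loss of ethene and gives 14 directly, so step 8 is not needed.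

2. Step 10 (labelled). The catalyst may discriminate poorly between the two enantiotopic esters. Trans-lactonisation at the mono-lactone stage may scramble the pairing. Acyl substitution by the phenol may be sluggish. The fallback sets out from 15 and returns at 17, using only known reactions. Compound 15 is lactonised without stereocontrol by catalytic diphenyl phosphate (toluene, 50 °C) to the racemate, from which 17 is separated by preparative chromatography on a chiral stationary phase. The unwanted enantiomer of 17 F3 is recycled: saponification (LiOH, aq. THF) gives the meso diacid diphenol F4, and its relactonisation with the same acid returns the racemate for another pass.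

3. Step 4. The photodimerisation may give head-to-head or anti dimers, the formyl group may sequester the Lewis acid, or the aldehyde may undergo its own photoreactions. The fallback sets out from 5 and returns at 6. Compound 5 is converted (ethylene glycol, TsOH, toluene, water removal) into the dioxolane-protected coumarin F5, which removes the photoactive aldehyde. F5 is irradiated (350 nm) in water as the 2:1 inclusion complex in cucurbit[8]uril, whose cavity enforces the stacked head-to-tail pairing, to give the bis-dioxolane dimer F6. Aqueous HCl/THF then hydrolyses the acetals to 6.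

**Further compounds**

F1 | step 7 | di-tert-butyl all-cis-2,4-bis[3-formyl-4-(2-methylbut-3-en-2-yloxy)-2-(SEM-oxy)phenyl]cyclobutane-1,3-dicarboxylate (meso) | CC(C)(C)OC(=O)[C@H]1[C@@H](c2ccc(OC(C)(C)C=C)c(C=O)c2OCOCC[Si](C)(C)C)[C@@H](C(=O)OC(C)(C)C)[C@H]1c3ccc(OC(C)(C)C=C)c(C=O)c3OCOCC[Si](C)(C)C
F2 | step 7 | di-tert-butyl all-cis-2,4-bis[4-(2-methylbut-3-en-2-yloxy)-2-(SEM-oxy)-3-vinylphenyl]cyclobutane-1,3-dicarboxylate (meso) | CC(C)(C)OC(=O)[C@H]1[C@@H](c2ccc(OC(C)(C)C=C)c(C=C)c2OCOCC[Si](C)(C)C)[C@@H](C(=O)OC(C)(C)C)[C@H]1c3ccc(OC(C)(C)C=C)c(C=C)c3OCOCC[Si](C)(C)C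
F3 | step 10 | enantiomer of 17 | CC1(C)C=Cc2c(ccc3c2OC(=O)[C@@H]2[C@H]3[C@@H]3C(=O)Oc4c5c(ccc4[C@@H]32)OC(C)(C)C=C5)O1
F4 | step 10 | all-cis-2,4-bis(5-hydroxy-2,2-dimethyl-2H-chromen-6-yl)cyclobutane-1,3-dicarboxylic acid (meso) | OC(=O)[C@H]1[C@@H](c2ccc3OC(C)(C)C=Cc3c2O)[C@@H](C(=O)O)[C@H]1c4ccc5OC(C)(C)C=Cc5c4O
F5 | step 4 | 8-(1,3-dioxolan-2-yl)-7-fluoro-2H-chromen-2-one | O=c1ccc2ccc(F)c(C3OCCO3)c2o1
F6 | step 4 | racemic syn head-to-tail cyclobutane bis-lactone dimer of F5 (all-cis; one enantiomer drawn) | C1(OCCO1)c2c(F)ccc3c2OC(=O)[C@H]4[C@@H]3[C@H]5C(=O)Oc6c(C7OCCO7)c(F)ccc6[C@H]54
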